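**Retrosynthetic overview**
- The target is (+)-catechin-(4α→8)-(−)-epigallocatechin 3-O-gallate. The last step is global O-debenzylation. The lower unit is assembled from (−)-epigallocatechin (both stereocentres intact) and purchased tri-O-benzylgallic acid.
- The 3-OH and 4-H of the upper unit come from hydroboration–oxidation of a 4-aryl-flav-3-ene, anti to the C2 aryl group. This sets C3 and C4 in one step from C2 alone.
- Key disconnection, interflavan C4–C8 bond: both carbons are acceptors in their precursors (C4 is the carbonyl carbon of a flavanone, C8 is the C–Br carbon of the 8-bromo lower unit). The flavanone is used with reversed polarity, as its N-tosylhydrazone/diazo compound (a C4 vinyl-anion equivalent), in a palladium-catalysed coupling.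
- No ring is built. Ring C of the upper unit goes flavanone → flav-3-ene → flavan-3-ol, and (2S)-eriodictyol supplies C2, the only source of upper-unit chirality.

Assumption: (−)-epigallocatechin 1 and (2S)-eriodictyol 6 are bought as single enantiomers (≥98% ee), 3,4,5-tris(benzyloxy)benzoic acid 4 is bought, and the ee of 6 and 7 is checked by chiral HPLC.

**Route**

Step 1
Reactants: 1 (−)-epigallocatechin (EGC)
Product: 2 5,7,3',4',5'-penta-O-benzyl-(−)-epigallocatechin
Conditions: BnBr (5.5 equiv), K2CO3 (6 equiv), degassed DMF, under argon, 0 °C to rt, 16 h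
Reagents that add atoms: benzyl bromide, BrCc1ccccc1
Why: Williamson etherification of the five phenols under carbonate base, which does not deprotonate the secondary 3-OH; exclusion of air protects the pyrogallol ring and the low temperature avoids C2 epimerisation, so both stereocentres are untouched.

Step 2
Reactants: 2 5,7,3',4',5'-penta-O-benzyl-(−)-epigallocatechin
Product: 3 8-bromo-5,7,3',4',5'-penta-O-benzyl-(−)-epigallocatechin
Conditions: NBS (1.02 equiv), CH2Cl2, −78 °C to 0 °C, dark
Reagents that add atoms: N-bromosuccinimide, O=C1CCC(=O)N1Br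
Why: Electrophilic aromatic bromination of the phloroglucinol-type ring A, the most electron-rich ring, goes to C8 (para to the 5-OBn and less hindered than C6 between two benzyloxy groups), as known for benzylated flavan-3-ols with a free 3-OH; no stereocentre is touched.

Step 3
Reactants: 3 8-bromo-5,7,3',4',5'-penta-O-benzyl-(−)-epigallocatechin (1.0 equiv); 4 3,4,5-tris(benzyloxy)benzoic acid (1.5 equiv)
Product: 5 8-bromo-octa-O-benzyl-EGCG
Conditions: DCC (1.6 equiv), DMAP (0.3 equiv), CH2Cl2, 0 °C to rt, 24 h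
Reagents that add atoms: none
Why: Steglich esterification of the only free hydroxyl (the axial 3-OH) through the DMAP-activated acyl group, with retention at C3 because the C–O bond of the alcohol is not broken; the aryl bromide is inert.

Step 4
Reactants: 6 (2S)-eriodictyol
Product: 7 (2S)-7,3',4'-tris(benzyloxy)-5-hydroxyflavanone
Conditions: BnBr (3.1 equiv), K2CO3 (3.3 equiv), DMF, under argon, 0 °C to rt, 6 h; recrystallise
Reagents that add atoms: benzyl bromide, BrCc1ccccc1
Why: Williamson etherification alkylates the three free phenols while the 5-OH, hydrogen-bonded to the C4 carbonyl, stays free; low temperature and short time limit base-induced ring opening to the chalcone, which would racemise C2.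

Step 5
Reactants: 7 (2S)-7,3',4'-tris(benzyloxy)-5-hydroxyflavanone (1.3 equiv); 5 8-bromo-octa-O-benzyl-EGCG (1.0 equiv)
Product: 10 (2S)-4-aryl-flav-3-ene coupling product (C4 of the upper unit bonded to C8 of octa-O-benzyl-EGCG), via C4 tosylhydrazone 8 (not isolated), via 4-diazoflavan 9 (not isolated)
Conditions: TsNHNH2 (1.3 equiv), 1,4-dioxane, 80 °C, 3 h; then 5, Pd2(dba)3 (4 mol%), XPhos (16 mol%), LiOtBu (4.5 equiv), 1,4-dioxane, 90 °C, dark, 12 h
Reagents that add atoms: none
Why: Barluenga–Valdés cross-coupling: condensation gives tosylhydrazone 8, LiOtBu converts it (Bamford–Stevens) into diazo compound 9, whose carbon (the former carbonyl carbon, now a donor) attacks the divalent arylpalladium bromide formed by oxidative addition of zerovalent palladium to 5, and carbene migratory insertion followed by β-hydride elimination from C3 gives the C3=C4 alkene; C2 is not involved and no new stereocentre is formed.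

Step 6
Reactants: 10 (2S)-4-aryl-flav-3-ene coupling product
Product: 12 7,3',4'-tri-O-benzyl-(+)-catechin-(4α→8)-octa-O-benzyl-(−)-EGCG, via C3 alkylborane 11 (not isolated)
Conditions: BH3·THF (5 equiv), THF, 0 °C to rt, 6 h; then 3 M aq NaOAc, 30% H2O2, 0 °C to rt
Reagents that add atoms: hydrogen peroxide, OO
Why: Hydroboration–oxidation: BH3 adds syn across the trisubstituted C3=C4 bond with boron at the less substituted C3 and from the β face, opposite the C2 aryl group (the known course for flav-3-enes and 1-arylcycloalkenes), and C–B oxidation with retention gives the 3β-OH trans to both the 2α-aryl and the 4α-aryl (2,3-trans-3,4-trans, upper unit 2R,3S,4S); acetate-buffered peroxide spares the gallate ester.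

Step 7
Reactants: 12 7,3',4'-tri-O-benzyl-(+)-catechin-(4α→8)-octa-O-benzyl-(−)-EGCG
Product: 13 (+)-catechin-(4α→8)-(−)-epigallocatechin 3-O-gallate (target)
Conditions: H2 (1 atm), Pd(OH)2/C (20 wt%), THF/MeOH/H2O 20:1:1, rt; filter, Sephadex LH-20, lyophilise
Reagents that add atoms: none
Why: Catalytic hydrogenolysis of all eleven benzyl ethers under neutral conditions, standard for benzylated proanthocyanidin gallates, leaves the ester, the C4–C8 bond and all five stereocentres intact.

**Compound list**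

1 | (−)-epigallocatechin (EGC), (2R,3R) | O[C@@H]1Cc2c(O)cc(O)cc2O[C@@H]1c1cc(O)c(O)c(O)c1 | starting material
2 | 5,7,3',4',5'-penta-O-benzyl-(−)-epigallocatechin: (2R,3R)-5,7-bis(benzyloxy)-2-[3,4,5-tris(benzyloxy)phenyl]chroman-3-ol | O[C@@H]1Cc2c(OCc3ccccc3)cc(OCc3ccccc3)cc2O[C@@H]1c1cc(OCc2ccccc2)c(OCc2ccccc2)c(OCc2ccccc2)c1 | intermediate
3 | 8-bromo-5,7,3',4',5'-penta-O-benzyl-(−)-epigallocatechin (Br at C8 of ring A, between O1 and the 7-OBn; free 3-OH) | O[C@@H]1Cc2c(OCc3ccccc3)cc(OCc3ccccc3)c(Br)c2O[C@@H]1c1cc(OCc2ccccc2)c(OCc2ccccc2)c(OCc2ccccc2)c1 | intermediate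
4 | 3,4,5-tris(benzyloxy)benzoic acid (tri-O-benzylgallic acid) | O=C(O)c1cc(OCc2ccccc2)c(OCc2ccccc2)c(OCc2ccccc2)c1 | starting material
5 | 8-bromo-octa-O-benzyl-EGCG: (2R,3R)-8-bromo-5,7-bis(benzyloxy)-2-[3,4,5-tris(benzyloxy)phenyl]chroman-3-yl 3,4,5-tris(benzyloxy)benzoate | O=C(O[C@@H]1Cc2c(OCc3ccccc3)cc(OCc3ccccc3)c(Br)c2O[C@@H]1c1cc(OCc2ccccc2)c(OCc2ccccc2)c(OCc2ccccc2)c1)c1cc(OCc2ccccc2)c(OCc2ccccc2)c(OCc2ccccc2)c1 | intermediate
6 | (2S)-eriodictyol, (2S)-5,7,3',4'-tetrahydroxyflavanone | Oc1cc(O)c2c(c1)O[C@H](c1ccc(O)c(O)c1)CC2=O | starting material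
7 | (2S)-7,3',4'-tris(benzyloxy)-5-hydroxyflavanone | c1ccccc1COc1cc(O)c2c(c1)O[C@H](c1ccc(OCc3ccccc3)c(OCc3ccccc3)c1)CC2=O | intermediate
8 | C4 N-tosylhydrazone of 7 (C=N geometry not defined) | c1ccccc1COc1cc(O)c2c(c1)O[C@H](c1ccc(OCc3ccccc3)c(OCc3ccccc3)c1)CC2=NNS(=O)(=O)c1ccc(C)cc1 | intermediate (not isolated)
9 | (2S)-7,3',4'-tris(benzyloxy)-4-diazoflavan-5-ol | c1ccccc1COc1cc(O)c2c(c1)O[C@H](c1ccc(OCc3ccccc3)c(OCc3ccccc3)c1)CC2=[N+]=[N-] | intermediate (not isolated)
10 | octa-O-benzyl-EGCG carrying at C8 the C4 of (2S)-7,3',4'-tris(benzyloxy)-5-hydroxyflav-3-ene (2H-chromene, C3=C4) | O=C(O[C@@H]1Cc2c(OCc3ccccc3)cc(OCc3ccccc3)c(C3=C[C@@H](c4ccc(OCc5ccccc5)c(OCc5ccccc5)c4)Oc4cc(OCc5ccccc5)cc(O)c34)c2O[C@@H]1c1cc(OCc2ccccc2)c(OCc2ccccc2)c(OCc2ccccc2)c1)c1cc(OCc2ccccc2)c(OCc2ccccc2)c(OCc2ccccc2)c1 | intermediate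
11 | C3 alkylborane from 10: 2α-aryl, 3β-BH2, 4β-H, 4α-aryl (drawn as RBH2 with free 5-OH; in the flask the phenol is O-borylated) | O=C(O[C@@H]1Cc2c(OCc3ccccc3)cc(OCc3ccccc3)c([C@@H]3c4c(O)cc(OCc5ccccc5)cc4O[C@H](c4ccc(OCc5ccccc5)c(OCc5ccccc5)c4)[C@H]3B)c2O[C@@H]1c1cc(OCc2ccccc2)c(OCc2ccccc2)c(OCc2ccccc2)c1)c1cc(OCc2ccccc2)c(OCc2ccccc2)c(OCc2ccccc2)c1 | intermediate (not isolated)
12 | 7,3',4'-tri-O-benzyl-(+)-catechin-(4α→8)-octa-O-benzyl-(−)-EGCG; upper unit (2R,3S,4S) with 2-aryl α, 3-OH β, 4-aryl α; lower unit (2R,3R) | O=C(O[C@@H]1Cc2c(OCc3ccccc3)cc(OCc3ccccc3)c([C@@H]3c4c(O)cc(OCc5ccccc5)cc4O[C@H](c4ccc(OCc5ccccc5)c(OCc5ccccc5)c4)[C@H]3O)c2O[C@@H]1c1cc(OCc2ccccc2)c(OCc2ccccc2)c(OCc2ccccc2)c1)c1cc(OCc2ccccc2)c(OCc2ccccc2)c(OCc2ccccc2)c1 | intermediate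
13 | (+)-catechin-(4α→8)-(−)-epigallocatechin 3-O-gallate; upper unit (2R,3S,4S), lower unit (2R,3R) | O=C(O[C@@H]1Cc2c(O)cc(O)c([C@@H]3c4c(O)cc(O)cc4O[C@H](c4ccc(O)c(O)c4)[C@H]3O)c2O[C@@H]1c1cc(O)c(O)c(O)c1)c1cc(O)c(O)c(O)c1 | target

**Summary**

Total step count: 7. Longest linear sequence: 6 (steps 1, 2, 3, 5, 6, 7 from EGC).

Steps most likely to fail:

1. Step 5 (key coupling). The bromide 5 is very electron-rich and flanked by two oxygen substituents, and the carbene insertion is congested. Side paths are carbene 1,2-hydrogen shift from 9 without coupling, migration of the double bond to C2=C3, thermal 6π ring opening of the 2H-chromene 10 at 90 °C (both would erode C2), and attack of LiOtBu on the gallate ester. The fallback sets out from 7 (with 5) and comes back to the route at 10. Ketone 7 is condensed with 2,4,6-triisopropylbenzenesulfonyl hydrazide (MeOH, cat. HCl, rt) to the trisylhydrazone F1. Treatment with n-BuLi (3.3 equiv) in THF/TMEDA at −78 °C to 0 °C (Shapiro reaction) gives the C4 vinyllithium F2 as its lithium 5-phenoxide, and ZnCl2 converts it into the vinylzinc chloride F3. Negishi coupling of F3 with 5 (Pd2(dba)3, SPhos, THF, 40 °C) gives 10. C4 is still the donor, now as a stoichiometric vinyl anion instead of a catalytic carbene; the temperature is lower and the organozinc tolerates the ester.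

2. Step 6 (hydroboration–oxidation). The bulky, twisted C4 aryl group may slow the addition or lower the facial selectivity set by the C2 aryl, and a slow hydroboration gives BH3 time to attack the gallate ester.

3. Step 4 (benzylation of the flavanone). Carbonate base can open the pyranone ring to the 2'-hydroxychalcone and so lower the ee of 7, and that loss would be carried into the upper unit. The fallback bypasses 6: it sets out from purchased 5,7-dihydroxychromone in place of 6 and comes back to the route at 7. Selective 7-O-benzylation (BnBr, K2CO3, acetone, rt; the chelated 5-OH stays free, and there is no stereocentre to lose) gives 7-benzyloxy-5-hydroxychromone F4. Asymmetric 1,4-addition of purchased 3,4-bis(benzyloxy)phenylboronic acid (3 mol% [Rh(OH)(cod)]2, the MeO-BIPHEP enantiomer that gives the 2S product, toluene/H2O, rt, no added base) then gives 7 directly in high ee.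

**Further compounds**

F1 | step 5 | C4 2,4,6-triisopropylbenzenesulfonyl hydrazone of 7 | c1ccccc1COc1cc(O)c2c(c1)O[C@H](c1ccc(OCc3ccccc3)c(OCc3ccccc3)c1)CC2=NNS(=O)(=O)c1c(C(C)C)cc(C(C)C)cc1C(C)C
F2 | step 5 | (2S)-7,3',4'-tris(benzyloxy)-4-lithioflav-3-ene, lithium 5-phenoxide | [Li]C1=C[C@@H](c2ccc(OCc3ccccc3)c(OCc3ccccc3)c2)Oc2cc(OCc3ccccc3)cc(O[Li])c12
F3 | step 5 | (2S)-7,3',4'-tris(benzyloxy)flav-3-en-4-ylzinc chloride, lithium 5-phenoxide | Cl[Zn]C1=C[C@@H](c2ccc(OCc3ccccc3)c(OCc3ccccc3)c2)Oc2cc(OCc3ccccc3)cc(O[Li])c12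
F4 | step 4 | 7-benzyloxy-5-hydroxychromone | O=c1ccoc2cc(OCc3ccccc3)cc(O)c12
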